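**Strategy.** The route rests on disconnecting the C2–C3 bond of the ten-membered carbocycle (C1–C10), where the allylic acetoxy carbon C2 sits between the quaternary ring-fusion carbon C1 and the C3=C4/C5=C6 diene. An intramolecular Nozaki–Hiyama–Kishi reaction of a seco-aldehyde that already carries the epoxycyclohexane, the β-hydroxy-γ-lactone and a dienyl iodide closes this ring last and sets C2 in the same operation. The cyclohexane comes from a Sharpless epoxide by cation–olefin cyclization (C1, C10 and C14 relayed), the lactone stereocentres from one bought methyl-bearing lactone through an aldol reaction, and the diene from a lactone-bound alkyne.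

Key step: step 22

Remark: briarane numbering is used throughout (C1 quaternary with Me-15; C2–C9 in the ten-membered ring; C10 ring-fusion CH; C11–C14 cyclohexane with Me-20 on C11; C16 = CH2 on C5; lactone C7–O–C19(=O)–C17(Me-18)–C8). Compounds 11, 16 and 23 are taken as commercial.

Step 1
Reactants: 1 geranyl acetate
Product: 2 (2E,6E)-8-hydroxygeranyl acetate
Conditions: SeO2 (cat.), t-BuOOH, salicylic acid (cat.), CH2Cl2, rt
Reagents that add atoms: selenium dioxide O=[Se]=O (catalytic oxygen carrier); tert-butyl hydroperoxide CC(C)(C)OO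
Why: Sharpless–Umbreit allylic oxidation (ene/[2,3] shift) should hydroxylate the E-methyl group of the distal trisubstituted alkene selectively.

Step 2
Reactants: 2 (2E,6E)-8-hydroxygeranyl acetate
Product: 3 (6R,7R)-6,7-epoxy-8-hydroxygeranyl acetate
Conditions: Ti(OiPr)4 (cat.), D-(−)-diethyl tartrate, t-BuOOH, 4 Å MS, CH2Cl2, −20 °C
Reagents that add atoms: tert-butyl hydroperoxide CC(C)(C)OO
Why: Sharpless asymmetric epoxidation of the allylic alcohol; D-(−)-DET should give the (R,R)-epoxide, the one catalyst-set element from which C1, C10 and C14 are later relayed.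

Step 3
Reactants: 3 (6R,7R)-6,7-epoxy-8-hydroxygeranyl acetate
Product: 4 TBDPS ether of 3
Conditions: TBDPSCl, imidazole, DMF, 0 °C → rt
Reagents that add atoms: tert-butyl(chloro)diphenylsilane CC(C)(C)[Si](Cl)(c1ccccc1)c1ccccc1
Why: Standard silylation; it masks the future C2 oxygen and prevents chelation-directed opening of the epoxy alcohol.

Step 4
Reactants: 4 TBDPS ether
Product: 5 cyclohexenol (C9 acetate, C2 OTBDPS, 14β-OH equatorial, C11=C12)
Conditions: ZrCl4, CH2Cl2, −78 → −30 °C
Reagents that add atoms: none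
Why: Lewis-acid epoxy-olefin (cation–olefin) cyclization through a chair: the C10=C11 alkene attacks the tertiary epoxide carbon C1 with inversion, C9 and C2 end up equatorial and Me-15 axial, so the epoxide configuration sets C1 and C10; loss of H-12 should give the endocyclic alkene.

Step 5
Reactants: 5 cyclohexenol
Product: 6 C14 ketone
Conditions: Dess–Martin periodinane, NaHCO3, CH2Cl2, 0 °C
Reagents that add atoms: none
Why: Dess–Martin oxidation under buffered conditions should avoid conjugation of the β,γ-unsaturated ketone, which is used directly.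

Step 6
Reactants: 6 C14 ketone
Product: 7 14α-alcohol (axial)
Conditions: L-Selectride, THF, −78 °C
Reagents that add atoms: none
Why: The bulky hydride should attack the 2,2-disubstituted cyclohexanone from the equatorial direction (as with 4,4-dimethyl-3-keto terpenoids), giving the axial 14α-alcohol, i.e. net inversion at C14.

Step 7
Reactants: 7 14α-alcohol
Product: 8 11α,12α-epoxide
Conditions: VO(acac)2 (cat.), t-BuOOH, CH2Cl2, 0 °C → rt
Reagents that add atoms: tert-butyl hydroperoxide CC(C)(C)OO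
Why: Hydroxyl-directed vanadium epoxidation; the axial homoallylic 14α-OH should deliver oxygen to the α-face of C11=C12, while the acetate keeps C9–O from directing.

Step 8
Reactants: 8 epoxy acetate
Product: 9 9,14-diol
Conditions: K2CO3, MeOH, 0 °C
Reagents that add atoms: none
Why: Methanolysis of the primary acetate; the epoxide is inert to carbonate, and the α-alkoxide cannot reach the α-epoxide from the back.

Step 9
Reactants: 9 9,14-diol
Product: 10 epoxy aldehyde (C9 CHO, 14α-OH)
Conditions: TEMPO (cat.), PhI(OAc)2, CH2Cl2, rt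
Reagents that add atoms: none
Why: TEMPO/BAIB oxidation is selective for the primary alcohol; the trans relation of C9 and 14α-OH excludes lactol formation and over-oxidation.

Step 10
Reactants: 11 (R)-4-methyldihydrofuran-2(3H)-one
Product: 12 (3R,4S)-3-hydroxy-4-methyldihydrofuran-2(3H)-one
Conditions: LDA, THF, −78 °C; then 2-(phenylsulfonyl)-3-phenyloxaziridine
Reagents that add atoms: 2-(phenylsulfonyl)-3-phenyloxaziridine O=S(=O)(N1OC1c1ccccc1)c1ccccc1
Why: Davis enolate hydroxylation, expected anti to the 4-methyl group (this centre is enolized again in step 12).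

Step 11
Reactants: 12 hydroxy lactone
Product: 13 (3R,4S)-4-methyl-3-(triethylsilyloxy)dihydrofuran-2(3H)-one
Conditions: TESCl, imidazole, DMF, rt
Reagents that add atoms: chlorotriethylsilane CC[Si](Cl)(CC)CC
Why: Standard silylation to give an α-silyloxy lactone that can be enolized.

Step 12
Reactants: 10 epoxy aldehyde; 13 silyloxy lactone
Product: 15 tris-TES aldol product (C8–C9 bond; C8-, C9- and C14-OTES), via aldol diol 14 (not isolated)
Conditions: 13, LDA, THF, −78 °C; then 10; then TESOTf, −78 → 0 °C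
Reagents that add atoms: triethylsilyl triflate CC[Si](CC)(CC)OS(=O)(=O)C(F)(F)F
Why: Lithium enolate aldol addition through a Zimmerman–Traxler chair: the aldehyde should enter anti to the methyl group (C8 relative to C17) and the ring-locked enolate geometry places O8 and O9 syn (C9); a second equivalent of enolate deprotonates 14-OH, and both alkoxides are silylated in the flask.

Step 13
Reactants: 15 tris-TES aldol product; 16 tert-butyldimethyl(prop-2-yn-1-yloxy)silane
Product: 17 hydroxy ynone (C7 ketone, C19 CH2OH)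
Conditions: 16, n-BuLi, THF, −78 °C; then 15, −78 → −40 °C
Reagents that add atoms: none
Why: Acetylide addition to the lactone carbonyl C7 should stop at the lithium hemiketal, which opens on work-up to the γ-hydroxy ynone and brings in C6, C5 and C16.

Step 14
Reactants: 17 hydroxy ynone
Product: 18 (7S)-propargylic 7,19-diol
Conditions: RuCl[(R,R)-TsDPEN](p-cymene) (cat.), i-PrOH, rt
Reagents that add atoms: none
Why: Noyori asymmetric transfer hydrogenation of the alkynyl ketone under reagent control (alkyne as the π-substituent) should set 7S.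

Step 15
Reactants: 18 propargylic diol
Product: 20 alkynyl lactone (C19 carbonyl, ring O on C7), via lactol 19 (not isolated)
Conditions: TEMPO (cat.), PhI(OAc)2, CH2Cl2, rt
Reagents that add atoms: none
Why: Oxidative lactonization of the 1,4-diol: the primary C19 alcohol is oxidized first, the aldehyde is trapped by 7-OH (9-O is silylated) and the lactol is oxidized on to the butanolide.

Step 16
Reactants: 20 alkynyl lactone
Product: 21 tetraol (8-, 9-, 14-, 16-OH; C2 OTBDPS kept)
Conditions: HF·pyridine, pyridine, THF, 0 °C → rt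
Reagents that add atoms: none
Why: Buffered fluoride desilylation should cleave the TES ethers and the primary TBS ether while the neopentyl TBDPS ether and the epoxide survive.

Step 17
Reactants: 21 tetraol
Product: 22 (Z)-alkenylstannane (SnBu3 on C5, cis to C7)
Conditions: [Cp*RuCl]4 (cat.), Bu3SnH, CH2Cl2, rt
Reagents that add atoms: tributyltin hydride CCCC[SnH](CCCC)CCCC
Why: Ruthenium-catalysed trans-hydrostannation directed by the propargylic 16-OH should place tin on C5 and add H and Sn anti, which fixes the C5=C6 geometry of the target.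

Step 18
Reactants: 22 alkenylstannane; 23 (E)-1,2-diiodoethene
Product: 24 dienyl iodide (E C3=C4; C4 cis to C7)
Conditions: 23 (excess), Pd2(dba)3 (cat.), AsPh3, CuI (cat.), DMF, rt
Reagents that add atoms: none
Why: Stille coupling with retention at both alkenes; the excess of diiodide should keep it to mono-coupling.

Step 19
Reactants: 24 dienyl iodide
Product: 25 9,14,16-triacetate
Conditions: Ac2O, pyridine, DMAP (cat.), CH2Cl2, rt
Reagents that add atoms: acetic anhydride CC(=O)OC(C)=O
Why: Acetylation of the primary and the two secondary hydroxyls; the tertiary 8-OH should stay free.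

Step 20
Reactants: 25 triacetate
Product: 26 C2 primary alcohol
Conditions: TBAF, AcOH, THF, rt
Reagents that add atoms: none
Why: Buffered fluoride cleavage of the TBDPS ether; the buffer should suppress acetyl migration and lactone opening.

Step 21
Reactants: 26 C2 primary alcohol
Product: 27 seco-aldehyde (C2 CHO, C3 iodide)
Conditions: Dess–Martin periodinane, NaHCO3, CH2Cl2, 0 °C → rt
Reagents that add atoms: none
Why: Dess–Martin oxidation of the neopentyl alcohol; 9-OAc blocks lactol formation and the tertiary 8-OH is inert.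

Step 22
Reactants: 27 seco-aldehyde
Product: 28 macrocyclic (2S)-alcohol
Conditions: CrCl2 (excess), NiCl2 (cat.), DMSO, rt, high dilution (slow addition)
Reagents that add atoms: none
Why: Ni(0) inserts into the C3–I bond and transmetalates to Cr(III), and the configurationally stable dienylchromium adds to the C2 aldehyde (intramolecular Nozaki–Hiyama–Kishi reaction, the closest precedent being NHK closures of nine- and ten-membered carbocycles). The ten-membered ring C1–C10 closes in a 10-exo-trig addition, helped by the trans-diequatorial exit of C2 and C9 from the cyclohexane and by the cis relation of C4 and C7 on C5=C6. The new stereocentre C2 is set by the quaternary C1: the ring bond C1–C10 lies anti to the incoming C3, Me-15 flanks the trajectory and the chromium-bound oxygen points outwards toward C14 (Felkin–Anh), which should give 2S. The step needs chemoselectivity for the alkenyl iodide over the acetates, the lactone, the free 8-OH and the epoxide, which organochromium reagents normally show, and retention of the E C3=C4 geometry, which the alkenyl–chromium bond secures. High dilution should suppress oligomerisation.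

Step 23
Reactants: 28 macrocyclic alcohol
Product: 29 CNP0250433.1 (target)
Conditions: Ac2O, pyridine, DMAP (cat.), CH2Cl2, rt
Reagents that add atoms: acetic anhydride CC(=O)OC(C)=O
Why: Acetylation of the allylic 2-OH; the tertiary 8-OH should remain free as in the target.

**Compound list**

1 | geranyl acetate | CC(C)=CCC/C(C)=C/COC(C)=O | starting material
2 | (2E,6E)-8-hydroxygeranyl acetate | OC/C(C)=C/CC/C(C)=C/COC(C)=O | intermediate
3 | (2E)-5-[(2R,3R)-3-(hydroxymethyl)-3-methyloxiran-2-yl]-3-methylpent-2-enyl acetate | CC(=O)OC/C=C(\C)CC[C@H]1O[C@]1(C)CO | intermediate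
4 | TBDPS ether of 3 | CC(=O)OC/C=C(\C)CC[C@H]1O[C@]1(C)CO[Si](c2ccccc2)(c2ccccc2)C(C)(C)C | intermediate
5 | cyclohexenol: C10 bears CH2OAc (β), C1 bears Me (β) and CH2OTBDPS (α), 14β-OH, C11=C12 | CC(=O)OC[C@H]1C(C)=CC[C@@H](O)[C@]1(C)CO[Si](c2ccccc2)(c2ccccc2)C(C)(C)C | intermediate
6 | C14 ketone of 5 | CC(=O)OC[C@H]1C(C)=CCC(=O)[C@]1(C)CO[Si](c2ccccc2)(c2ccccc2)C(C)(C)C | intermediate
7 | 14α-alcohol (C14 epimer of 5) | CC(=O)OC[C@H]1C(C)=CC[C@H](O)[C@]1(C)CO[Si](c2ccccc2)(c2ccccc2)C(C)(C)C | intermediate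
8 | 11α,12α-epoxide of 7 | CC(=O)OC[C@H]1[C@]2(C)O[C@@H]2C[C@H](O)[C@]1(C)CO[Si](c3ccccc3)(c3ccccc3)C(C)(C)C | intermediate
9 | epoxy 9,14-diol | OC[C@H]1[C@]2(C)O[C@@H]2C[C@H](O)[C@]1(C)CO[Si](c3ccccc3)(c3ccccc3)C(C)(C)C | intermediate
10 | epoxy aldehyde (C9 CHO, 14α-OH) | O=C[C@H]1[C@]2(C)O[C@@H]2C[C@H](O)[C@]1(C)CO[Si](c3ccccc3)(c3ccccc3)C(C)(C)C | intermediate
11 | (R)-4-methyldihydrofuran-2(3H)-one | O=C1OC[C@H](C)C1 | starting material
12 | (3R,4S)-3-hydroxy-4-methyldihydrofuran-2(3H)-one | O=C1OC[C@H](C)[C@H]1O | intermediate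
13 | (3R,4S)-4-methyl-3-(triethylsilyloxy)dihydrofuran-2(3H)-one | O=C1OC[C@H](C)[C@H]1O[Si](CC)(CC)CC | intermediate
14 | aldol diol (9-OH, 14-OH; present as its dilithium alkoxide, drawn neutral) | O=C1OC[C@H](C)[C@@]1(O[Si](CC)(CC)CC)[C@@H](O)[C@H]1[C@]2(C)O[C@@H]2C[C@H](O)[C@]1(C)CO[Si](c3ccccc3)(c3ccccc3)C(C)(C)C | intermediate (not isolated)
15 | tris-TES aldol product (lactone carbonyl = C7, ring O on C19) | O=C1OC[C@H](C)[C@@]1(O[Si](CC)(CC)CC)[C@@H](O[Si](CC)(CC)CC)[C@H]1[C@]2(C)O[C@@H]2C[C@H](O[Si](CC)(CC)CC)[C@]1(C)CO[Si](c3ccccc3)(c3ccccc3)C(C)(C)C | intermediate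
16 | tert-butyldimethyl(prop-2-yn-1-yloxy)silane | C#CCO[Si](C)(C)C(C)(C)C | starting material
17 | hydroxy ynone (C7 ketone, C19 CH2OH) | OC[C@H](C)[C@](O[Si](CC)(CC)CC)(C(=O)C#CCO[Si](C)(C)C(C)(C)C)[C@@H](O[Si](CC)(CC)CC)[C@H]1[C@]2(C)O[C@@H]2C[C@H](O[Si](CC)(CC)CC)[C@]1(C)CO[Si](c3ccccc3)(c3ccccc3)C(C)(C)C | intermediate
18 | (7S)-propargylic 7,19-diol | OC[C@H](C)[C@](O[Si](CC)(CC)CC)([C@@H](O)C#CCO[Si](C)(C)C(C)(C)C)[C@@H](O[Si](CC)(CC)CC)[C@H]1[C@]2(C)O[C@@H]2C[C@H](O[Si](CC)(CC)CC)[C@]1(C)CO[Si](c3ccccc3)(c3ccccc3)C(C)(C)C | intermediate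
19 | lactol (C19 hemiacetal with 7-O) | CC(C)(C)[Si](C)(C)OCC#C[C@@H]1OC(O)[C@H](C)[C@@]1(O[Si](CC)(CC)CC)[C@@H](O[Si](CC)(CC)CC)[C@H]1[C@]2(C)O[C@@H]2C[C@H](O[Si](CC)(CC)CC)[C@]1(C)CO[Si](c3ccccc3)(c3ccccc3)C(C)(C)C | intermediate (not isolated)
20 | alkynyl lactone (C19 carbonyl, ring O on C7), fully silylated | CC(C)(C)[Si](C)(C)OCC#C[C@@H]1OC(=O)[C@H](C)[C@@]1(O[Si](CC)(CC)CC)[C@@H](O[Si](CC)(CC)CC)[C@H]1[C@]2(C)O[C@@H]2C[C@H](O[Si](CC)(CC)CC)[C@]1(C)CO[Si](c3ccccc3)(c3ccccc3)C(C)(C)C | intermediate
21 | alkynyl lactone tetraol (C2 OTBDPS) | OCC#C[C@@H]1OC(=O)[C@H](C)[C@@]1(O)[C@@H](O)[C@H]1[C@]2(C)O[C@@H]2C[C@H](O)[C@]1(C)CO[Si](c3ccccc3)(c3ccccc3)C(C)(C)C | intermediate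
22 | (Z)-alkenylstannane (Bu3Sn on C5, cis to C7) | CCCC[Sn](CCCC)(CCCC)/C(CO)=C\[C@@H]1OC(=O)[C@H](C)[C@@]1(O)[C@@H](O)[C@H]1[C@]2(C)O[C@@H]2C[C@H](O)[C@]1(C)CO[Si](c3ccccc3)(c3ccccc3)C(C)(C)C | intermediate
23 | (E)-1,2-diiodoethene | I/C=C/I | starting material
24 | dienyl iodide tetraol | I/C=C/C(CO)=C\[C@@H]1OC(=O)[C@H](C)[C@@]1(O)[C@@H](O)[C@H]1[C@]2(C)O[C@@H]2C[C@H](O)[C@]1(C)CO[Si](c3ccccc3)(c3ccccc3)C(C)(C)C | intermediate
25 | 9,14,16-triacetate (8-OH free, C2 OTBDPS) | I/C=C/C(COC(C)=O)=C\[C@@H]1OC(=O)[C@H](C)[C@@]1(O)[C@@H](OC(C)=O)[C@H]1[C@]2(C)O[C@@H]2C[C@H](OC(C)=O)[C@]1(C)CO[Si](c3ccccc3)(c3ccccc3)C(C)(C)C | intermediate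
26 | C2 primary alcohol | I/C=C/C(COC(C)=O)=C\[C@@H]1OC(=O)[C@H](C)[C@@]1(O)[C@@H](OC(C)=O)[C@H]1[C@]2(C)O[C@@H]2C[C@H](OC(C)=O)[C@]1(C)CO | intermediate
27 | seco-aldehyde (C2 CHO, C3 iodide) | I/C=C/C(COC(C)=O)=C\[C@@H]1OC(=O)[C@H](C)[C@@]1(O)[C@@H](OC(C)=O)[C@H]1[C@]2(C)O[C@@H]2C[C@H](OC(C)=O)[C@]1(C)C=O | intermediate
28 | 2-deacetyl target (macrocyclic 2S alcohol) | CC(=O)OCC1=C/[C@@H]2OC(=O)[C@H](C)[C@@]2(O)[C@@H](OC(C)=O)[C@H]2[C@]3(C)O[C@@H]3C[C@H](OC(C)=O)[C@]2(C)[C@@H](O)\C=C\1 | intermediate
29 | CNP0250433.1 | CC(=O)OCC1=C/[C@@H]2OC(=O)[C@H](C)[C@@]2(O)[C@@H](OC(C)=O)[C@H]2[C@]3(C)O[C@@H]3C[C@H](OC(C)=O)[C@]2(C)[C@@H](OC(C)=O)\C=C\1 | target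

**Count.** Total: 23 steps. Longest linear sequence: 21 steps (steps 1–9 and 12–23, from geranyl acetate).

**Steps most likely to fail**

1. Step 22 (ring closure). The alkenylchromium may add to the wrong face of the C2 aldehyde, since the facial preference rests only on the conformation of the forming ring. The fallback sets out from 27: the same closure then delivers the 2-epimeric macrocyclic alcohol F4. Dess–Martin oxidation gives the ring dienone F5 (C2 ketone), and C2 is set instead by reagent-controlled CBS reduction (oxazaborolidine antipode chosen for 2S, catecholborane, −78 °C). This returns to the route at 28.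

2. Step 12 (aldol). The doubly flanked aldehyde may react slowly or through its other face, so that C9 is formed with the wrong configuration. The fallback sets out from 10 and 13: the aldol is quenched without silylation and the 9-epimeric aldol diol F2 (alone or mixed with 14) is isolated. Dess–Martin oxidation gives the 9,14-diketone F3, and C9 is then set by hydride delivery instead of C–C bond formation. L-Selectride should reduce C14 as in step 6 and C9 by Felkin–Anh attack anti to C1, giving 14, which is silylated (TESOTf, 2,6-lutidine) to return at 15.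

3. Step 4 (cyclization). The C11 cation may lose the wrong proton (exocyclic alkene) or be captured before elimination, and the Lewis acid may ionize the allylic acetate. The fallback sets out from 4: a titanocene(III) radical epoxide opening and 6-endo cyclization (Cp2TiCl2, Mn, THF) should give the exocyclic alkene isomer F1 selectively. This is isomerized to the endocyclic alkene with RhCl3·3H2O in EtOH, through the less hindered C12–H, and returns at 5.

Further compounds
F1 | step 4 | exocyclic (C11=CH2) isomer of 5 | CC(=O)OC[C@H]1C(=C)CC[C@@H](O)[C@]1(C)CO[Si](c2ccccc2)(c2ccccc2)C(C)(C)C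
F2 | step 12 | 9-epimer of aldol diol 14 | O=C1OC[C@H](C)[C@@]1(O[Si](CC)(CC)CC)[C@H](O)[C@H]1[C@]2(C)O[C@@H]2C[C@H](O)[C@]1(C)CO[Si](c3ccccc3)(c3ccccc3)C(C)(C)C
F3 | step 12 | 9,14-diketone | O=C1OC[C@H](C)[C@@]1(O[Si](CC)(CC)CC)C(=O)[C@H]1[C@]2(C)O[C@@H]2CC(=O)[C@]1(C)CO[Si](c3ccccc3)(c3ccccc3)C(C)(C)C
F4 | step 22 | 2-epimer of 28 | CC(=O)OCC1=C/[C@@H]2OC(=O)[C@H](C)[C@@]2(O)[C@@H](OC(C)=O)[C@H]2[C@]3(C)O[C@@H]3C[C@H](OC(C)=O)[C@]2(C)[C@H](O)\C=C\1
F5 | step 22 | macrocyclic C2 ketone (dienone) | CC(=O)OCC1=C/[C@@H]2OC(=O)[C@H](C)[C@@]2(O)[C@@H](OC(C)=O)[C@H]2[C@]3(C)O[C@@H]3C[C@H](OC(C)=O)[C@]2(C)C(=O)\C=C\1
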